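Compound numbers are fixed by the steps below. Ring A is the methyl benzoate ring (C1 to C6), ring B is the acyl ring (C1′ to C6′).

## Analysis of the target

The target 9 is a depside: two benzene rings joined by one aryl ester. Ring A carries CO2CH3 at C1, OH at C2, CH3 at C3, the depside oxygen at C4, H at C5 and CH3 at C6. Ring B carries the depside carbonyl at C1′, three neighbouring OH groups at C2′, C3′ and C4′, H at C5′ and CH3 at C6′. There is no stereocentre, so the problem is one of constitution and chemoselectivity only.

The sensitive groups are the aryl ester, which base, alkoxide or amine will cleave or transesterify, and the free pyrogallol unit of ring B, which autoxidises easily, above all as a phenolate. The synthesis is hard for two reasons. Ring B is pentasubstituted with three adjacent free phenols next to the carbonyl. And the ester bond joins a carbonyl flanked by C2′–O and C6′–CH3 to an oxygen (O4) flanked by the C3 methyl, so a direct esterification is hindered on both sides. Any protection on ring B must also come off under conditions that leave the depside bond alone.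

The feature that invites the chosen strategy is this: C1′ (with its carbonyl) and C6′ (with its methyl) are neighbours and map exactly onto the two sp carbons of a but-2-ynoate ester. The other four ring atoms, C2′ to C5′, carry O, O, O, H, which is the pattern of a 1,2,3-trioxygenated diene. Ring B can therefore be built by benzannulation on an ynoate that is already bound to ring A.

## Retrosynthetic reasoning

**9 to 8.** Only the three O–Si bonds on ring B are cut. Silyl ethers are chosen because they come with the diene of the key step at no extra cost, and because they fall off in dilute acid, which the aryl ester tolerates. The forward step must free the pyrogallol unit without base.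

**8 to 7 to 6 + 3.** Ring B is cut at C1′–C2′ and C5′–C6′, and a two-carbon saturated bridge is put back across C2′ and C5′. This is the reverse of a Diels–Alder reaction followed by a cycloreversion (Alder–Rickert sequence). The cut is made here because it turns C1′ and C6′ into the alkyne carbons of the ynoate 6 and puts all three oxygens and the C5′ hydrogen on the cyclic diene 3. The gain is twofold. The pentasubstituted ring is assembled with every substituent in place by the ring construction itself. And the depside bond no longer has to be made at a crowded benzoate carbonyl; it is already present in 6 as the ester of a linear ynoic acid. The forward reaction has to deliver one orientation of diene on ynoate (the oxygen-bearing diene terminus next to the ester carbon) and then expel the bridge to aromatise.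

**6 to 4 + 5.** The ester bond C(=O)–O4 is cut. With the rod-like acid 5 there is no steric problem at O4. The forward reaction has to choose O4 over O2; O2–H is locked in a hydrogen bond to the C1 ester and is flanked on both sides, whereas O4–H is free and more acidic.

**3 to 2 to 1.** The three O–Si bonds of 3 are cut, giving the reductone 2, which goes back to the aromatic triol 1 by removal of one equivalent of hydrogen. The oxygen pattern of a cheap arene is thus lifted onto a diene and later moved onto a new ring. The forward steps are a partial hydrogenation and an exhaustive O-silylation with enolisation.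

## Alternatives that were turned down

**Alternative 1:** the textbook cut through the depside ester C1′(=O)–O4. It gives phenol 4 and 2,3,4-tris(benzyloxy)-6-methylbenzoic acid A2, which would be made from 5-methylbenzene-1,2,3-triol A1 by tris-benzylation, ring formylation beside the methyl group and aldehyde oxidation. The forward key step is acylation of 4 by activated A2 to the tribenzyl depside A3, followed by hydrogenolysis to 9.
- Structure: the acyl carbon of A2 sits between C2′–O and C6′–CH3, and O4 sits beside the C3 methyl, so the key step is the most hindered esterification this target offers.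
- Step economy: three steps only decorate an existing ring to reach A2, and the route needs five in all, so nothing is saved.
- Strategy: no part of the skeleton is built. The route is reliable and is kept as the fallback for the key step.

**Alternative 2:** a polyketide-type closure of ring B at the aldol bond C1′–C6′, combined with formation of the ester from an acylketene. In the forward direction, thermal cycloreversion of the dioxinone A4 gives an acylketene, which 4 traps as the aryl 3,5,7-trioxooctanoate A5; base then closes A5 by aldol condensation to the orsellinate depside A6.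
- Mechanism: in A5 the enol oxygen at C5 of the chain lies six atoms from an aryl ester carbonyl whose leaving group is a stabilised phenoxide. Lactonisation with expulsion of 4 should outrun the carbon–carbon closure.
- Structure: A6 lacks the oxygen at C3′. Adding it late means electrophilic substitution and oxidation at C3′ in competition with C5′ and with C5 of ring A.
- Step economy: at least two further steps of doubtful selectivity after the key step, plus the steps to A4.

**Alternative 3:** the same two ring bonds as in the chosen route, but with a furan as the four-carbon partner. Diels–Alder reaction of 3,4-bis(benzyloxy)furan A7 with 6 would give the oxanorbornadiene A8; acid-induced opening of the oxygen bridge and hydrogenolysis would follow.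
- Mechanism: the bridge opens at the bridgehead whose cation avoids placing charge on the ester-bearing carbon. That is the bridgehead next to C1′, with charge spread to C6′ and to a benzyloxy carbon. The oxygen then stays on the bridgehead next to C6′.
- Outcome: the product A9 carries OH at C5′ and H at C2′, a constitutional isomer of the pattern needed.
- Step economy and reactivity: A7 is not commercial, and furan cycloadditions with β-substituted ynoates are reversible.

Key step: step 4

Remark on the chemistry: the target has no stereocentre; the transient cycloadduct 7 forms as a racemate and its two bridgehead centres are destroyed in the same step.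

## Route

Step 1
Reactants: 1 pyrogallol (benzene-1,2,3-triol)
Product: 2 2,3-dihydroxycyclohex-2-en-1-one
Conditions: H2 (100 bar), Raney Ni, NaOH (1.05 equiv), H2O, 50 °C; then aq. HCl to pH 2, N2
Reagents that add atoms: none
Why: Partial catalytic hydrogenation of a polyhydric phenolate, the reaction type that turns resorcinol into cyclohexane-1,3-dione; uptake should stop after one equivalent of H2 because the product is the delocalised enolate of a cyclic 2-hydroxy-1,3-dione, which resists further reduction.

Step 2
Reactants: 2 2,3-dihydroxycyclohex-2-en-1-one
Product: 3 1,2,3-tris(trimethylsilyloxy)cyclohexa-1,3-diene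
Conditions: Me3SiOTf (3.5 equiv), Et3N (4.5 equiv), Et2O, 0 °C to rt, N2; decant from the ammonium salt, bulb-to-bulb distillation
Reagents that add atoms: trimethylsilyl trifluoromethanesulfonate, C[Si](C)(C)OS(=O)(=O)C(F)(F)F
Why: O-Silylation of both hydroxyls followed by soft enolisation of the vinylogous ester (silyl triflate on the carbonyl oxygen, deprotonation by Et3N), the standard route to silyloxy dienes from cyclic 1,3-diones; the intermediate tris(silyloxy)allyl cation is symmetric, so deprotonation at either flanking CH2 should give the same diene.

Step 3
Reactants: 4 methyl 2,4-dihydroxy-3,6-dimethylbenzoate; 5 but-2-ynoic acid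
Product: 6 methyl 4-(but-2-ynoyloxy)-2-hydroxy-3,6-dimethylbenzoate
Conditions: DCC (1.1 equiv), DMAP (5 mol %), CH2Cl2, −10 to 0 °C
Reagents that add atoms: none
Why: Steglich carbodiimide esterification; O4–H is free and the more acidic phenol (para to the ester), whereas O2–H is tied up in a hydrogen bond to the C1 ester and flanked on both sides, so monoacylation at O4 is expected, and the linear ynoic acid meets no steric barrier beside the C3 methyl.

Step 4
Reactants: 6 methyl 4-(but-2-ynoyloxy)-2-hydroxy-3,6-dimethylbenzoate; 3 1,2,3-tris(trimethylsilyloxy)cyclohexa-1,3-diene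
Product: 8 methyl 2-hydroxy-3,6-dimethyl-4-{[6-methyl-2,3,4-tris(trimethylsilyloxy)benzoyl]oxy}benzoate, via bicyclo[2.2.2]octadiene cycloadduct 7 (not isolated)
Conditions: 3 (3 equiv), neat, sealed tube, argon, 140 °C then 180 °C; volatiles removed in vacuo, crude carried on
Reagents that add atoms: none
Why: A thermal normal-demand Diels–Alder reaction between the electron-rich diene 3 and the aryl ynoate 6 (whose aryloxy group lowers the LUMO relative to an alkyl ynoate) gives the bicyclo[2.2.2]octa-2,5-diene 7, which on further heating undergoes a retro-Diels–Alder reaction that expels its saturated two-carbon bridge as ethene and leaves ring B aromatic (Alder–Rickert sequence). The closest known reaction type is the resorcylate synthesis from 1,3-bis(silyloxy)cyclohexa-1,3-dienes and alkynoates, including β-alkyl-substituted and macrocyclic ynoates, run neat at comparable temperatures. Ring B is closed by an intermolecular suprafacial [4+2] cycloaddition that forms C1′–C2′ and C5′–C6′ at once, and the cycloreversion is made irreversible by aromatisation and loss of a gas. The two bridgehead stereocentres of racemic 7 are erased by the cycloreversion, so no stereocontrol is needed. The step needs regiocontrol: the unsubstituted terminus C4 of 3 is the nucleophilic one (the silyloxy groups on C1 and C3 both raise the HOMO coefficient there, only the one on C2 opposes, and C4 is the less hindered end) and should bond to the methyl-bearing β-carbon of 6, the site of the largest LUMO coefficient, which puts the C1 silyloxy group next to the ester carbon as C2′ requires. It also needs extrusion of ethene to win over cycloreversion to the starting materials, which the aromatic stabilisation gained only on ethene loss should secure. The chelated O2–H of 6 is a poor silyl acceptor, and the excess of 3 covers any silyl transfer to it, which step 5 would undo in any case.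

Step 5
Reactants: 8 methyl 2-hydroxy-3,6-dimethyl-4-{[6-methyl-2,3,4-tris(trimethylsilyloxy)benzoyl]oxy}benzoate
Product: 9 methyl 2-hydroxy-3,6-dimethyl-4-[(2,3,4-trihydroxy-6-methylbenzoyl)oxy]benzoate
Conditions: 1 M aq. HCl, THF (degassed), 0 °C to rt, argon; extraction and crystallisation under argon
Reagents that add atoms: none
Why: Acid hydrolysis of aryl trimethylsilyl ethers, which is fast in dilute aqueous acid where the aryl ester and the methyl ester are inert; no base is present, so neither transesterification of the depside nor phenolate autoxidation of the pyrogallol ring is invited.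

## Compound list

1 | pyrogallol (benzene-1,2,3-triol) | Oc1cccc(O)c1O | starting material
2 | 2,3-dihydroxycyclohex-2-en-1-one | O=C1CCCC(O)=C1O | intermediate
3 | 1,2,3-tris(trimethylsilyloxy)cyclohexa-1,3-diene | C[Si](C)(C)OC1=CCCC(O[Si](C)(C)C)=C1O[Si](C)(C)C | intermediate
4 | methyl 2,4-dihydroxy-3,6-dimethylbenzoate | COC(=O)c1c(C)cc(O)c(C)c1O | starting material
5 | but-2-ynoic acid | CC#CC(=O)O | starting material
6 | methyl 4-(but-2-ynoyloxy)-2-hydroxy-3,6-dimethylbenzoate | COC(=O)c1c(C)cc(OC(=O)C#CC)c(C)c1O | intermediate
7 | 3-hydroxy-4-(methoxycarbonyl)-2,5-dimethylphenyl 3-methyl-1,5,6-tris(trimethylsilyloxy)bicyclo[2.2.2]octa-2,5-diene-2-carboxylate (racemic, one enantiomer drawn) | C[Si](C)(C)O[C@]12CC[C@H](C(C)=C1C(=O)Oc3cc(C)c(C(=O)OC)c(O)c3C)C(O[Si](C)(C)C)=C2O[Si](C)(C)C | intermediate (not isolated)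
8 | methyl 2-hydroxy-3,6-dimethyl-4-{[6-methyl-2,3,4-tris(trimethylsilyloxy)benzoyl]oxy}benzoate | COC(=O)c1c(C)cc(OC(=O)c2c(C)cc(O[Si](C)(C)C)c(O[Si](C)(C)C)c2O[Si](C)(C)C)c(C)c1O | intermediate
9 | methyl 2-hydroxy-3,6-dimethyl-4-[(2,3,4-trihydroxy-6-methylbenzoyl)oxy]benzoate | COC(=O)c1c(C)cc(OC(=O)c2c(C)cc(O)c(O)c2O)c(C)c1O | target

## Step count and risk

Total step count: 5. Longest linear sequence: 4 steps (steps 1, 2, 4 and 5, from 1 to 9); the second branch (step 3) joins at step 4. Steps 1 and 3 follow close precedent and are judged the most secure.

**Step 4 (key step).** The cycloaddition may be too slow, because the ynoate carries a β-methyl group and must bond to a fully substituted, silyloxy-bearing diene terminus. Slow cycloaddition leaves room for thermal decay of the diene and for silyl transfer from the diene to the phenol. Regiocontrol may also erode, because the silyloxy group on C2 of the diene works against the other two donors.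

Fallback (sets out from 4, comes back at 9): the depside bond is made the classical way. Commercial 5-methylbenzene-1,2,3-triol is tribenzylated (BnBr, K2CO3, DMF) to 1,2,3-tris(benzyloxy)-5-methylbenzene F1. Vilsmeier–Haack formylation beside the methyl group (POCl3, DMF) gives 2,3,4-tris(benzyloxy)-6-methylbenzaldehyde F2, and Pinnick oxidation (NaClO2, NaH2PO4, 2-methylbut-2-ene, tBuOH/H2O) gives 2,3,4-tris(benzyloxy)-6-methylbenzoic acid F3. Steglich coupling of F3 with 4 (DCC, DMAP, CH2Cl2) gives methyl 2-hydroxy-3,6-dimethyl-4-{[2,3,4-tris(benzyloxy)-6-methylbenzoyl]oxy}benzoate F4, and hydrogenolysis (H2, Pd/C, EtOAc) returns to 9.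

**Step 2.** The third silylation (the enolisation) may stay incomplete, the reductone may autoxidise before it is capped, and the tris(silyl) dienol ether may hydrolyse during isolation, since all three oxygens carry the most labile silyl group.

Fallback (sets out from 2, comes back at 9): the two hydroxyls are fixed as robust ethers before the diene is made. 2 is O-benzylated twice (BnBr, K2CO3, DMF) to 2,3-bis(benzyloxy)cyclohex-2-en-1-one F5. Kinetic enolisation (LiN(iPr)2, THF, −78 °C) and O-silylation (Me3SiCl) give 1,2-bis(benzyloxy)-3-(trimethylsilyloxy)cyclohexa-1,3-diene F6. Either site of enolisation would lead to the same oxygen pattern on ring B. The same cycloaddition and cycloreversion with 6, with an acidic work-up, should give methyl 4-{[2,3-bis(benzyloxy)-4-hydroxy-6-methylbenzoyl]oxy}-2-hydroxy-3,6-dimethylbenzoate F7, and hydrogenolysis (H2, Pd/C, EtOAc) gives 9.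

**Step 5.** The hydrolysis itself is mild; the risk lies in isolation. The freed pyrogallol ring may autoxidise, and material may be lost when the polar triol is separated from siloxane residues and from any minor regioisomer carried over from step 4.

Fallback (sets out from 8, comes back at 9): crude 8 is converted directly by desilylative acetylation (Ac2O, cat. Cu(OTf)2, CH2Cl2, rt) into methyl 2-(acetyloxy)-3,6-dimethyl-4-{[2,3,4-tris(acetyloxy)-6-methylbenzoyl]oxy}benzoate F8. F8 is not oxidisable and can be purified by crystallisation or chromatography. Acid methanolysis of the four aryl acetates (HCl in MeOH, 0 °C to rt, argon) should then give 9 after evaporation alone, because the doubly ortho-substituted depside ester is far more hindered than the acetates.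

## Further compounds

F1 | step 4 | 1,2,3-tris(benzyloxy)-5-methylbenzene | Cc1cc(OCc2ccccc2)c(OCc2ccccc2)c(OCc2ccccc2)c1
F2 | step 4 | 2,3,4-tris(benzyloxy)-6-methylbenzaldehyde | Cc1cc(OCc2ccccc2)c(OCc2ccccc2)c(OCc2ccccc2)c1C=O
F3 | step 4 | 2,3,4-tris(benzyloxy)-6-methylbenzoic acid | Cc1cc(OCc2ccccc2)c(OCc2ccccc2)c(OCc2ccccc2)c1C(=O)O
F4 | step 4 | methyl 2-hydroxy-3,6-dimethyl-4-{[2,3,4-tris(benzyloxy)-6-methylbenzoyl]oxy}benzoate | COC(=O)c1c(C)cc(OC(=O)c2c(C)cc(OCc3ccccc3)c(OCc3ccccc3)c2OCc4ccccc4)c(C)c1O
F5 | step 2 | 2,3-bis(benzyloxy)cyclohex-2-en-1-one | O=C1CCCC(OCc2ccccc2)=C1OCc3ccccc3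
F6 | step 2 | 1,2-bis(benzyloxy)-3-(trimethylsilyloxy)cyclohexa-1,3-diene | C[Si](C)(C)OC1=CCCC(OCc2ccccc2)=C1OCc3ccccc3
F7 | step 2 | methyl 4-{[2,3-bis(benzyloxy)-4-hydroxy-6-methylbenzoyl]oxy}-2-hydroxy-3,6-dimethylbenzoate | COC(=O)c1c(C)cc(OC(=O)c2c(C)cc(O)c(OCc3ccccc3)c2OCc4ccccc4)c(C)c1O
F8 | step 5 | methyl 2-(acetyloxy)-3,6-dimethyl-4-{[2,3,4-tris(acetyloxy)-6-methylbenzoyl]oxy}benzoate | COC(=O)c1c(C)cc(OC(=O)c2c(C)cc(OC(C)=O)c(OC(C)=O)c2OC(C)=O)c(C)c1OC(C)=O
A1 | alternative 1 | 5-methylbenzene-1,2,3-triol | Cc1cc(O)c(O)c(O)c1
A2 | alternative 1 | 2,3,4-tris(benzyloxy)-6-methylbenzoic acid | Cc1cc(OCc2ccccc2)c(OCc2ccccc2)c(OCc2ccccc2)c1C(=O)O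
A3 | alternative 1 | methyl 2-hydroxy-3,6-dimethyl-4-{[2,3,4-tris(benzyloxy)-6-methylbenzoyl]oxy}benzoate | COC(=O)c1c(C)cc(OC(=O)c2c(C)cc(OCc3ccccc3)c(OCc3ccccc3)c2OCc4ccccc4)c(C)c1O
A4 | alternative 2 | 6-(2,4-dioxopentyl)-2,2-dimethyl-4H-1,3-dioxin-4-one | CC(=O)CC(=O)CC1=CC(=O)OC(C)(C)O1
A5 | alternative 2 | 3-hydroxy-4-(methoxycarbonyl)-2,5-dimethylphenyl 3,5,7-trioxooctanoate | CC(=O)CC(=O)CC(=O)CC(=O)Oc1cc(C)c(C(=O)OC)c(O)c1C
A6 | alternative 2 | methyl 4-[(2,4-dihydroxy-6-methylbenzoyl)oxy]-2-hydroxy-3,6-dimethylbenzoate | COC(=O)c1c(C)cc(OC(=O)c2c(C)cc(O)cc2O)c(C)c1O
A7 | alternative 3 | 3,4-bis(benzyloxy)furan | C(Oc1cocc1OCc2ccccc2)c3ccccc3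
A8 | alternative 3 | 3-hydroxy-4-(methoxycarbonyl)-2,5-dimethylphenyl 5,6-bis(benzyloxy)-3-methyl-7-oxabicyclo[2.2.1]hepta-2,5-diene-2-carboxylate (racemic, one enantiomer drawn) | CC1=C(C(=O)Oc3cc(C)c(C(=O)OC)c(O)c3C)[C@H]2O[C@@H]1C(OCc4ccccc4)=C2OCc5ccccc5
A9 | alternative 3 | methyl 4-{[4,5-bis(benzyloxy)-3-hydroxy-2-methylbenzoyl]oxy}-2-hydroxy-3,6-dimethylbenzoate | Cc1c(O)c(OCc2ccccc2)c(OCc2ccccc2)cc1C(=O)Oc1cc(C)c(C(=O)OC)c(O)c1C
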